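Abbreviation used throughout: TBS = tert-butyldimethylsilyl.

## The problem

6,8-Diprenylnaringenin (15) is a flavanone. Its hexasubstituted phloroglucinol ring A is fused through C4a–C8a to the pyranone ring C, the 4-hydroxyphenyl ring B sits on C2, and 3-methylbut-2-enyl (prenyl) groups sit on C6 and C8. The only stereocentre is C2 (S). No second centre exists from which it could be relayed, so its configuration must come from a catalyst, and any temporary centre made with it must be tied to it by a reliable relative preference. C2 is also fragile: it is a benzylic ether carbon β to the C4 ketone, and base opens ring C by retro-oxa-Michael reaction to the achiral 2′-hydroxychalcone. The ketone and the free phenols should therefore appear late and never meet strong base. The prenyl groups set the remaining limits. Each lies ortho to a phenol and closes to a dimethylchroman in strong acid, the CH2 groups are both benzylic and allylic and are the first C–H bonds to be oxidised, and the olefins exclude hydrogenolysis and electrophilic oxidants. Ring A is a regiochemical problem only if built piecemeal: in a symmetrical 2,4,6-trioxygenated benzaldehyde the two free ring carbons and the two ortho oxygens are equivalent, and the aldehyde carbon is C4. The enabling feature is the array O1–C8a–C4a–C4. With C4 at the aldehyde oxidation level it is an ortho-quinone methide heterodiene, and the C2–C3 unit it needs is the vinyl group of a 4-oxygenated styrene. Ring C, the bonds O1–C2 and C3–C4, and the C2 centre can then arise in one cycloaddition, with C4 arriving oxygenated.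

## Retrosynthesis

**15 ⇒ 14.** Three O–Si bonds are cut, leading back to the tris-TBS ether 14. Silyl ethers are the only phenol protection here that comes off near neutrality. Benzyl ethers would need hydrogenolysis (prenyl olefins), alkyl or acetal ethers strong acid (chroman formation), and esters base (ring opening at C2). Compound 14 has no free phenol beside a prenyl group, which the preceding oxidation needs. The forward step must cleave three aryl silyl ethers with buffered fluoride, so that no phenoxide persists long enough to open ring C.

**14 ⇒ 13 ⇒ 12.** No skeletal bond is cut; only the substituent and oxidation level at C4 change. Ketone 14 comes from flavan-4-ol 13, and 13 from the 4-methoxyflavan 12 by exchange of the C4 ether. The neighbouring choice, a flavan with CH2 at C4 and a later benzylic oxidation, would set C4–H against four benzylic, allylic prenyl C–H bonds. An oxygen already on C4 removes that competition. Compound 12 is also the safer carrier of C2, which is no longer β to a carbonyl group. The forward steps rely on C4 ionising far more readily than O1–C2 (three oxygen donors on ring A against one on ring B), and on an oxidant that is non-basic and inert to olefins.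

**12 ⇒ 5 + 8 + 9.** The bonds O1–C2 and C3–C4 are cut together, and the C4 methoxy group is traced to orthoformate 9. This gives salicylaldehyde 5, styrene 8 and 9. Cutting O1–C2 alone (an oxa-Michael closure) would leave a reversible, base-sensitive cyclisation to carry the whole stereochemical burden. Cutting C2–aryl (a conjugate arylation) would require a separately built, fully substituted benzopyranone. The double cut removes ring C, two bonds and both stereocentres at once and leaves one aromatic aldehyde and one styrene. The forward reaction must form the methoxy ortho-quinone methide from 5 and 9 under a chiral Brønsted acid, add 8 with facial control from the chiral counter-anion, and deliver the 2,4-cis adduct so that the configuration at C2 follows from that at C4. The acid must leave the prenyl groups and the free phenol alone.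

**5 ⇒ 3 ⇒ 1 + 2 (+ 4).** Two O–Si bonds are cut to give triol 3, then the two aryl–CH2 bonds of the prenyl groups, giving 2,4,6-trihydroxybenzaldehyde 1 and prenyl bromide 2. Because 1 is symmetrical, the two nuclear positions are the only free carbons and the two ortho hydroxyls are equivalent, so neither step has a regiochemical question. The forward reactions need C- over O-alkylation, a stop after two prenyl groups, and silylation by 4 that leaves one chelated hydroxyl free.

**8 ⇒ 6 + 4.** The O–Si bond of 8 is cut to 4-vinylphenol 7, which polymerises on storage and is therefore generated from 4-acetoxystyrene 6 and silylated at once with 4. The silyl ether makes the styrene electron-rich enough for the cycloaddition and leaves with the other two at the end.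

## Roads not taken

**Alternative 1:** Ring A would be written by a cyclobutenone–alkyne benzannulation, cutting C4a–C5, C5–C6 and C7–C8.
- Forward key step: cyclobutenone A2 opens on heating to a vinylketene, which adds siloxyalkyne A3 and electrocyclises to phenol A1.
- Merits: every ring-A substituent is placed by the connectivity of the two partners, and the three oxygens emerge differentiated (one free, two as triisopropylsilyl ethers).
- Weak points: the step addresses the part of 15 that is easiest to obtain otherwise. After A1 the C4 carbon, ring C and the C2 stereocentre are all still missing, so an acylation and a separate enantioselective ring closure remain. A2 and A3 each need several steps, and siloxyalkynes are moisture-sensitive.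
- Comparison: in one respect this road is better, because it cannot over-alkylate, whereas step 1 of the chosen route is a statistical C-alkylation. Against that the chosen plan has a ring A bought ready-made in 1, two steps from 1 to 5, and a key step that deals with C2.

**Alternative 2:** Ring A would be grown last, cutting C8–C8a and C4a–C5.
- Forward key step: the 2,4-diprenylated bis(trimethylsilyloxy)diene A6 adds across the bromo-enone of the (2S)-dihydropyranone A5. Loss of HBr and methanol aromatises the new ring to A4, one desilylation from 15.
- Merits: C2 would be set early by an established catalytic asymmetric hetero-Diels–Alder reaction leading to A5, and the route is convergent.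
- Weak points: A6 is substituted at both C2 and C4, so the annulation must form a hexasubstituted benzene from a hindered diene of uncertain geometry and a β-alkoxy enone that is a poor acceptor. The Lewis acid needed (typically TiCl4 or a silyl triflate) threatens the prenyl groups. In the adduct O1 is a leaving group β to the C4 carbonyl, so aromatisation by expulsion of O1 competes with loss of HBr and would open ring C.
- Comparison: this road has the firmer footing for the stereocentre, since its asymmetric step is known and step 4 of the chosen plan is not. The chosen plan sets against this that its bond-forming event is a known reaction in racemic form, that the annulation of A5 with A6 has no close model either, and that C2 never has to survive a ring-forming step next to it.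

**Alternative 3:** C2–C3 would be cut.
- Forward key step: α-diazoketone A8 loses nitrogen on a chiral divalent rhodium carboxylate dimer such as Rh2(PTTL)4, in the antipode that leads to the 2S series. The carbenoid carbon C3 inserts into a benzylic C–H bond of one of the two equivalent ortho 4-(silyloxy)benzyl ethers, closing ring C to A7 with C2 set.
- Merits: the ketone is in place directly, with no adjustment at C4. The two benzyl ethers are equivalent. The leftover 5-O-benzyl group would leave with the silyl ethers, by fluoride-triggered 1,6-elimination.
- Weak points: an acceptor-only carbenoid is the least selective class. The closure is a 1,6-insertion with the ether oxygen at the 1,5-position, so oxonium ylide formation followed by [1,2]-benzyl shift to a five-membered ring is a likely competitor. The electron-rich prenyl olefins and ring A invite cyclopropanation and arene addition. A8 must be made from a hindered 2,6-dialkoxybenzoic acid derivative over more steps than 5.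
- Comparison: this road finishes closer to the target oxidation state, and the chosen plan pays two extra steps (exchange and oxidation) for not doing so. The chosen plan sets against this a key step in which ion-pair catalysis should be compatible with olefins, and a precursor two steps from a commercial aldehyde.

Key step: step 4

Assumption: the absolute sense of induction of the chiral acid in step 4 cannot be deduced from structure alone; the catalyst enantiomer that favours the (2S,4S) adduct is the one used.

## Route

Step 1
Reactants: 1 2,4,6-trihydroxybenzaldehyde; 2 prenyl bromide (1-bromo-3-methylbut-2-ene)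
Product: 3 2,4,6-trihydroxy-3,5-bis(3-methylbut-2-en-1-yl)benzaldehyde
Conditions: 2 (2.1 equiv, slow addition), KOH (10% aq), 0 °C to rt
Reagents that add atoms: prenyl bromide, CC(C)=CCBr
Why: Nuclear C-alkylation of an ambident phloroglucinol phenoxide in water, the method used for prenylated acylphloroglucinols; the protic medium shields the oxygens so the allylic bromide is attacked at the two free ring carbons, and the formyl group lowers ring nucleophilicity enough that two equivalents should stop mainly at the 3,5-diprenyl stage.

Step 2
Reactants: 3 2,4,6-trihydroxy-3,5-bis(3-methylbut-2-en-1-yl)benzaldehyde; 4 tert-butyldimethylsilyl chloride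
Product: 5 4,6-bis(tert-butyldimethylsilyloxy)-2-hydroxy-3,5-bis(3-methylbut-2-en-1-yl)benzaldehyde
Conditions: TBSCl (2.1 equiv), imidazole (4 equiv), DMF, 0 °C to rt
Reagents that add atoms: tert-butyldimethylsilyl chloride, CC(C)(C)[Si](C)(C)Cl
Why: Phenol silylation with TBSCl and imidazole; the non-chelated 4-hydroxyl and one of the two equivalent ortho hydroxyls react, after which the last hydroxyl is locked in a hydrogen bond to the aldehyde and flanked by formyl and prenyl groups, so the third silylation should be much slower, as is usual in partial protection of 2,4,6-trihydroxyaryl carbonyl compounds.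

Step 3
Reactants: 6 4-acetoxystyrene; 4 tert-butyldimethylsilyl chloride
Product: 8 4-(tert-butyldimethylsilyloxy)styrene, via 4-vinylphenol 7 (not isolated)
Conditions: K2CO3 (0.1 equiv), MeOH, 0 °C; cold solvent exchange; TBSCl (1.2 equiv), imidazole (2.5 equiv), CH2Cl2, 0 °C to rt
Reagents that add atoms: tert-butyldimethylsilyl chloride, CC(C)(C)[Si](C)(C)Cl
Why: Base-catalysed methanolysis of the aryl acetate followed by phenol silylation; 4-vinylphenol polymerises on standing, so it is silylated directly without isolation.

Step 4
Reactants: 5 4,6-bis(tert-butyldimethylsilyloxy)-2-hydroxy-3,5-bis(3-methylbut-2-en-1-yl)benzaldehyde; 8 4-(tert-butyldimethylsilyloxy)styrene; 9 trimethyl orthoformate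
Product: 12 (2S,4S)-5,7-bis(tert-butyldimethylsilyloxy)-2-[4-(tert-butyldimethylsilyloxy)phenyl]-4-methoxy-6,8-bis(3-methylbut-2-en-1-yl)chromane (2,4-cis), via dimethyl acetal 10 (not isolated), via methoxy ortho-quinone methide 11 (not isolated)
Conditions: 9 (1.5 equiv), 3,3′-bis(2,4,6-triisopropylphenyl)-BINOL N-triflyl phosphoramide (10 mol %, enantiomer chosen for the configuration of 12), 5 Å MS, toluene, 0 °C; then 8 (2 equiv), −40 °C; Et3N quench at −40 °C; chromatography on Et3N-deactivated silica to remove any trans isomer
Reagents that add atoms: trimethyl orthoformate, COC(OC)OC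
Why: Proposed new method: acid-catalysed acetalisation of 5 by 9 gives 10, which loses methanol to the methoxy ortho-quinone methide 11, present as its O-protonated hydroxyaryl oxocarbenium form, hydrogen-bonded and ion-paired to the chiral phosphoramide anion; the closest known reactions are the racemic acid-catalysed salicylaldehyde, orthoformate and styrene synthesis of 2,4-cis-4-alkoxyflavans and chiral phosphoric acid-catalysed ortho-quinone methide cycloadditions with styrenes. The electron-rich styrene 8 adds in an asynchronous inverse-electron-demand hetero-[4+2], its CH2 terminus bonding to C4 first and the phenolic oxygen then capturing the developing 4-silyloxybenzyl cation at C2. Ring C is thus closed as a six-membered ring by an intermolecular [4+2] cycloaddition, which in its stepwise limit ends in a 6-exo capture of the C2 cation by O1. C4 is set by the face of the oxocarbenium left open in the chiral ion pair (catalyst control), and C2 is set relative to C4 by the 2,4-cis preference of the closure, in which aryl and methoxy groups both lie pseudo-equatorial in the forming half-chair (substrate control). Regiochemistry follows from polarity, since the nucleophilic terminus of 8 meets the electrophilic C4 and positive charge can develop only on the aryl-bearing carbon. Chemoselectivity over the two prenyl olefins rests on the much higher nucleophilicity of the conjugated silyloxystyrene used in excess and on an acid too weak at −40 °C to protonate a trisubstituted olefin, so the C8 prenyl group should not close onto the free phenol. Because C4 is erased later and a trans isomer would, in the stepwise limit, carry the opposite configuration at C2, the reaction is quenched cold to prevent re-ionisation at C4 and the trans isomer is removed at this stage.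

Step 5
Reactants: 12 (2S,4S)-5,7-bis(tert-butyldimethylsilyloxy)-2-[4-(tert-butyldimethylsilyloxy)phenyl]-4-methoxy-6,8-bis(3-methylbut-2-en-1-yl)chromane
Product: 13 (2S)-5,7-bis(tert-butyldimethylsilyloxy)-2-[4-(tert-butyldimethylsilyloxy)phenyl]-6,8-bis(3-methylbut-2-en-1-yl)chroman-4-ol (mixture of C4 epimers)
Conditions: PPTS (0.1 equiv), THF/H2O 5:1, 0 °C to rt
Reagents that add atoms: water, O
Why: SN1 solvolysis of a benzylic ether; C4 is attached to a ring bearing three oxygen donors (O1, C5–O, C7–O), so it should ionise under very mild acid and be captured by the large excess of water, while O1–C2, the aryl silyl ethers and the prenyl groups should tolerate PPTS at room temperature; either C4 epimer serves, since C4 becomes trigonal in the next step.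

Step 6
Reactants: 13 (2S)-5,7-bis(tert-butyldimethylsilyloxy)-2-[4-(tert-butyldimethylsilyloxy)phenyl]-6,8-bis(3-methylbut-2-en-1-yl)chroman-4-ol
Product: 14 (2S)-5,7-bis(tert-butyldimethylsilyloxy)-2-[4-(tert-butyldimethylsilyloxy)phenyl]-6,8-bis(3-methylbut-2-en-1-yl)chroman-4-one
Conditions: Dess–Martin periodinane (1.5 equiv), NaHCO3, CH2Cl2, 0 °C to rt
Reagents that add atoms: none
Why: Dess–Martin oxidation of a secondary benzylic alcohol under buffered, non-basic conditions; olefins, silyl ethers and the prenyl CH2 groups are inert to the periodinane, and no base is present to open ring C, so C2 should be retained.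

Step 7
Reactants: 14 (2S)-5,7-bis(tert-butyldimethylsilyloxy)-2-[4-(tert-butyldimethylsilyloxy)phenyl]-6,8-bis(3-methylbut-2-en-1-yl)chroman-4-one
Product: 15 (2S)-5,7-dihydroxy-2-(4-hydroxyphenyl)-6,8-bis(3-methylbut-2-en-1-yl)chroman-4-one (6,8-diprenylnaringenin)
Conditions: TBAF (3.5 equiv), AcOH (4 equiv), THF, 0 °C
Reagents that add atoms: none
Why: Fluoride cleavage of aryl silyl ethers; acetic acid protonates each phenoxide as it forms, which should suppress E1cB opening of ring C to the chalcone (the racemisation path of 5-hydroxyflavanones) while keeping the medium far too weakly acidic for prenyl–phenol cyclisation.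

## Compound list

1 | 2,4,6-trihydroxybenzaldehyde | O=Cc1c(O)cc(O)cc1O | starting material
2 | prenyl bromide (1-bromo-3-methylbut-2-ene) | CC(C)=CCBr | starting material
3 | 2,4,6-trihydroxy-3,5-bis(3-methylbut-2-en-1-yl)benzaldehyde | O=Cc1c(O)c(CC=C(C)C)c(O)c(CC=C(C)C)c1O | intermediate
4 | tert-butyldimethylsilyl chloride | CC(C)(C)[Si](C)(C)Cl | starting material
5 | 4,6-bis(tert-butyldimethylsilyloxy)-2-hydroxy-3,5-bis(3-methylbut-2-en-1-yl)benzaldehyde | O=Cc1c(O)c(CC=C(C)C)c(O[Si](C)(C)C(C)(C)C)c(CC=C(C)C)c1O[Si](C)(C)C(C)(C)C | intermediate
6 | 4-acetoxystyrene (4-vinylphenyl acetate) | CC(=O)Oc1ccc(C=C)cc1 | starting material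
7 | 4-vinylphenol | C=Cc1ccc(O)cc1 | intermediate (not isolated)
8 | 4-(tert-butyldimethylsilyloxy)styrene | C=Cc1ccc(O[Si](C)(C)C(C)(C)C)cc1 | intermediate
9 | trimethyl orthoformate | COC(OC)OC | starting material
10 | 3,5-bis(tert-butyldimethylsilyloxy)-2-(dimethoxymethyl)-4,6-bis(3-methylbut-2-en-1-yl)phenol (dimethyl acetal of 5) | COC(OC)c1c(O)c(CC=C(C)C)c(O[Si](C)(C)C(C)(C)C)c(CC=C(C)C)c1O[Si](C)(C)C(C)(C)C | intermediate (not isolated)
11 | 3,5-bis(tert-butyldimethylsilyloxy)-6-(methoxymethylidene)-2,4-bis(3-methylbut-2-en-1-yl)cyclohexa-2,4-dien-1-one (methoxy ortho-quinone methide, reacting as its O-protonated ion pair) | COC=C1C(=O)C(CC=C(C)C)=C(O[Si](C)(C)C(C)(C)C)C(CC=C(C)C)=C1O[Si](C)(C)C(C)(C)C | intermediate (not isolated)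
12 | (2S,4S)-5,7-bis(tert-butyldimethylsilyloxy)-2-[4-(tert-butyldimethylsilyloxy)phenyl]-4-methoxy-6,8-bis(3-methylbut-2-en-1-yl)chromane (2,4-cis) | CO[C@H]1C[C@@H](c2ccc(O[Si](C)(C)C(C)(C)C)cc2)Oc2c(CC=C(C)C)c(O[Si](C)(C)C(C)(C)C)c(CC=C(C)C)c(O[Si](C)(C)C(C)(C)C)c21 | intermediate
13 | (2S)-5,7-bis(tert-butyldimethylsilyloxy)-2-[4-(tert-butyldimethylsilyloxy)phenyl]-6,8-bis(3-methylbut-2-en-1-yl)chroman-4-ol (C4 epimers) | OC1C[C@@H](c2ccc(O[Si](C)(C)C(C)(C)C)cc2)Oc2c(CC=C(C)C)c(O[Si](C)(C)C(C)(C)C)c(CC=C(C)C)c(O[Si](C)(C)C(C)(C)C)c21 | intermediate
14 | (2S)-5,7-bis(tert-butyldimethylsilyloxy)-2-[4-(tert-butyldimethylsilyloxy)phenyl]-6,8-bis(3-methylbut-2-en-1-yl)chroman-4-one | O=C1C[C@@H](c2ccc(O[Si](C)(C)C(C)(C)C)cc2)Oc2c(CC=C(C)C)c(O[Si](C)(C)C(C)(C)C)c(CC=C(C)C)c(O[Si](C)(C)C(C)(C)C)c21 | intermediate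
15 | (2S)-5,7-dihydroxy-2-(4-hydroxyphenyl)-6,8-bis(3-methylbut-2-en-1-yl)chroman-4-one (6,8-diprenylnaringenin) | CC(C)=CCc1c(O)c(CC=C(C)C)c2c(c1O)C(=O)C[C@@H](c1ccc(O)cc1)O2 | target

## Summary and least certain steps

Total step count: 7. Longest linear sequence: 6 steps (1 → 3 → 5 → 12 → 13 → 14 → 15); step 3 supplies the styrene in a side branch.

**Step 4 (key step, proposed new method).**
- What may go wrong: weak enantiofacial discrimination, because an oxocarbenium stabilised by three ring oxygens reacts through a loose ion pair. The link between C2 and C4 may also erode through re-ionisation at C4 or an incomplete cis preference. Further risks are cationic oligomerisation of the styrene and acid-triggered closure of the C8 prenyl group onto the free phenol.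
- Fallback (known chemistry), setting out from 5, 8 and 9 and returning at 14: the three components are combined under an achiral acid (PPTS or TsOH, the established racemic reaction) to give the racemic 2,4-cis-4-methoxyflavan F1. The conditions of step 5 turn it into the racemic flavan-4-ol F2, and those of step 6 into the racemic flavanone F3. F3 is then resolved kinetically by asymmetric transfer hydrogenation with RuCl(p-cymene)[(R,R)-TsDPEN] in HCO2H/Et3N. By the usual facial preference for aryl ketones, this catalyst should reduce the (2R)-ketone to the (2R,4R)-cis-flavan-4-ol F4 and leave (2S)-ketone 14 to be recovered, at the cost of half the material.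

**Step 1.**
- What may go wrong: over-alkylation at an already prenylated carbon (dearomatised gem-diprenyl products), partial O-alkylation and incomplete reaction, so that 3 must be separated from a mixture.
- Fallback, setting out from 1 and 2 and returning at 3: O-alkylation with K2CO3 in acetone, which spares the chelated hydroxyl, should give 2-hydroxy-4,6-bis(3-methylbut-2-en-1-yloxy)benzaldehyde F5. This fixes the number of prenyl groups at two. A Lewis-acid-catalysed [1,3] O-to-C prenyl shift (Bi(OTf)3, CH2Cl2, low temperature, stopped before chroman formation) then moves both groups to the only free ring carbons, giving 3.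

**Step 5.**
- What may go wrong: loss of a C3 proton from the C4 cation (E1 elimination to the flav-3-ene) instead of capture by water. Under more forcing acid, heterolysis of O1–C2 would scramble C2.
- Fallback, setting out from 12 and returning at 14 (it also replaces step 6): the cation is intercepted by a soft nucleophile that captures it faster and irreversibly. Thiophenol with catalytic PPTS in CH2Cl2 should give the (2S)-4-(phenylsulfanyl)flavan F6. One equivalent of mCPBA at −78 °C oxidises sulfur in preference to the olefins and gives the sulfoxide F7. A Pummerer rearrangement (trifluoroacetic anhydride, 2,6-lutidine, then aqueous NaHCO3) then delivers ketone 14 without a free alcohol or a separate oxidant at C4.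

## Further compounds

F1 | step 4 | racemic (2S*,4S*)-5,7-bis(tert-butyldimethylsilyloxy)-2-[4-(tert-butyldimethylsilyloxy)phenyl]-4-methoxy-6,8-bis(3-methylbut-2-en-1-yl)chromane (relative configuration drawn) | CO[C@H]1C[C@@H](c2ccc(O[Si](C)(C)C(C)(C)C)cc2)Oc2c(CC=C(C)C)c(O[Si](C)(C)C(C)(C)C)c(CC=C(C)C)c(O[Si](C)(C)C(C)(C)C)c21
F2 | step 4 | racemic 5,7-bis(tert-butyldimethylsilyloxy)-2-[4-(tert-butyldimethylsilyloxy)phenyl]-6,8-bis(3-methylbut-2-en-1-yl)chroman-4-ol (C4 epimers) | OC1CC(c2ccc(O[Si](C)(C)C(C)(C)C)cc2)Oc2c(CC=C(C)C)c(O[Si](C)(C)C(C)(C)C)c(CC=C(C)C)c(O[Si](C)(C)C(C)(C)C)c21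
F3 | step 4 | racemic 5,7-bis(tert-butyldimethylsilyloxy)-2-[4-(tert-butyldimethylsilyloxy)phenyl]-6,8-bis(3-methylbut-2-en-1-yl)chroman-4-one | O=C1CC(c2ccc(O[Si](C)(C)C(C)(C)C)cc2)Oc2c(CC=C(C)C)c(O[Si](C)(C)C(C)(C)C)c(CC=C(C)C)c(O[Si](C)(C)C(C)(C)C)c21
F4 | step 4 | (2R,4R)-5,7-bis(tert-butyldimethylsilyloxy)-2-[4-(tert-butyldimethylsilyloxy)phenyl]-6,8-bis(3-methylbut-2-en-1-yl)chroman-4-ol (2,4-cis) | O[C@@H]1C[C@H](c2ccc(O[Si](C)(C)C(C)(C)C)cc2)Oc2c(CC=C(C)C)c(O[Si](C)(C)C(C)(C)C)c(CC=C(C)C)c(O[Si](C)(C)C(C)(C)C)c21
F5 | step 1 | 2-hydroxy-4,6-bis(3-methylbut-2-en-1-yloxy)benzaldehyde | O=Cc1c(O)cc(OCC=C(C)C)cc1OCC=C(C)C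
F6 | step 5 | (2S)-5,7-bis(tert-butyldimethylsilyloxy)-2-[4-(tert-butyldimethylsilyloxy)phenyl]-6,8-bis(3-methylbut-2-en-1-yl)-4-(phenylsulfanyl)chromane (C4 epimers) | c1ccccc1SC1C[C@@H](c2ccc(O[Si](C)(C)C(C)(C)C)cc2)Oc2c(CC=C(C)C)c(O[Si](C)(C)C(C)(C)C)c(CC=C(C)C)c(O[Si](C)(C)C(C)(C)C)c21
F7 | step 5 | (2S)-5,7-bis(tert-butyldimethylsilyloxy)-2-[4-(tert-butyldimethylsilyloxy)phenyl]-6,8-bis(3-methylbut-2-en-1-yl)-4-(phenylsulfinyl)chromane (C4 and sulfur epimers) | O=S(c1ccccc1)C1C[C@@H](c2ccc(O[Si](C)(C)C(C)(C)C)cc2)Oc2c(CC=C(C)C)c(O[Si](C)(C)C(C)(C)C)c(CC=C(C)C)c(O[Si](C)(C)C(C)(C)C)c21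
A1 | alternative 1 | 2,4-bis(3-methylbut-2-en-1-yl)-3,5-bis(triisopropylsilyloxy)phenol | Oc1cc(O[Si](C(C)C)(C(C)C)C(C)C)c(CC=C(C)C)c(O[Si](C(C)C)(C(C)C)C(C)C)c1CC=C(C)C
A2 | alternative 1 | 2-(3-methylbut-2-en-1-yl)-3-(triisopropylsilyloxy)cyclobut-2-en-1-one | O=C1CC(O[Si](C(C)C)(C(C)C)C(C)C)=C1CC=C(C)C
A3 | alternative 1 | 5-methyl-1-(triisopropylsilyloxy)hex-4-en-1-yne | CC(C)=CCC#CO[Si](C(C)C)(C(C)C)C(C)C
A4 | alternative 2 | (2S)-6,8-diprenylnaringenin 4′-O-tert-butyldimethylsilyl ether | CC(C)=CCc1c(O)c(CC=C(C)C)c2c(c1O)C(=O)C[C@@H](c1ccc(O[Si](C)(C)C(C)(C)C)cc1)O2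
A5 | alternative 2 | (2S)-5-bromo-2-[4-(tert-butyldimethylsilyloxy)phenyl]-2,3-dihydro-4H-pyran-4-one | O=C1C[C@@H](c2ccc(O[Si](C)(C)C(C)(C)C)cc2)OC=C1Br
A6 | alternative 2 | 1-methoxy-2,4-bis(3-methylbut-2-en-1-yl)-1,3-bis(trimethylsilyloxy)buta-1,3-diene | COC(O[Si](C)(C)C)=C(CC=C(C)C)C(O[Si](C)(C)C)=CCC=C(C)C
A7 | alternative 3 | (2S)-5-O-[4-(tert-butyldimethylsilyloxy)benzyl]-6,8-diprenylnaringenin 7,4′-bis(tert-butyldimethylsilyl) ether | CC(C)=CCc1c(O[Si](C)(C)C(C)(C)C)c(CC=C(C)C)c2c(c1OCc3ccc(O[Si](C)(C)C(C)(C)C)cc3)C(=O)C[C@@H](c4ccc(O[Si](C)(C)C(C)(C)C)cc4)O2
A8 | alternative 3 | 1-{2,6-bis[4-(tert-butyldimethylsilyloxy)benzyloxy]-4-(tert-butyldimethylsilyloxy)-3,5-bis(3-methylbut-2-en-1-yl)phenyl}-2-diazoethanone | [N-]=[N+]=CC(=O)c1c(OCc2ccc(O[Si](C)(C)C(C)(C)C)cc2)c(CC=C(C)C)c(O[Si](C)(C)C(C)(C)C)c(CC=C(C)C)c1OCc1ccc(O[Si](C)(C)C(C)(C)C)cc1
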